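## Analysis of the target

Atom labels (atoms carry the prefix C, compounds plain numbers): seven-membered ring C1 (CH–O–aroyl)–C2 (CH2)–C3 (C–CH3)–C7 (C–OH)–C8–C9 (CH2)–C10 (C(CH3)OH); five-membered ring C3–C4–C5–C6 (CH–isopropyl)–C7.

The target 30 is a daucane sesquiterpenoid: a cis-fused bicyclo[5.3.0]decane triol whose only secondary hydroxyl, at C1, is esterified with 4-methoxybenzoic acid. It has five stereocentres. On the cyclopentane the C3 methyl, the C7 hydroxyl and the C6 isopropyl group lie on one face; the C1 ester oxygen and the C10 methyl lie on that same face of the seven-membered ring, and the C10 hydroxyl on the other, so the C1 and C10 oxygens are trans. The sensitive points are the two tertiary alcohols (ionisation, elimination), the C7 hydroxyl, which faces C10 across the seven-membered ring and can bridge onto a C10 cation, and the aryl ester, which does not survive strong base or hydride. The hard parts are the two adjacent fully substituted fusion carbons, C3 (all carbon) and C7 (oxygenated), next to C6, and a trans-diol on a medium ring that is remote from the centres that must control it. The plan rests on C10: it carries a methyl group and sits between the oxygenated C1 and the methylene C9. Taking C10 out as a CH(CH3) unit next to a C1 ketone leaves a six-membered ring C1–C2–C3–C7–C8–C9, a cis-fused hydrindanone, which is much easier to assemble with both fusion centres and C6 in place than the hydroazulene itself.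

## Retrosynthetic reasoning

**C1–O ester.** Target 30 is cut at the ester into triol 28 and acid chloride 29. Of the three hydroxyls only the one at C1 is secondary, so the acylation needs no protecting group and is placed last, after all acidic and basic steps.

**C10–O bond.** Triol 28 is traced to epoxy alcohol 27 by opening at the tertiary C10 with inversion. This gives the trans relation of the C1 and C10 oxygens and keeps the C1 oxygen on the face where the epoxide sat. Epoxide 27 comes from alkenol 26, whose C7 hydroxyl can deliver the oxidant to its own face of the C1=C10 double bond.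

**C1=C10 alkene from a C1 ketone.** Alkenol 26 is the desilylated form of 25, which is the reduction product of enol triflate 24, made from ketone 22 by enolisation toward the more substituted C10. This removes the C1 oxygen for the moment, but fixes the double bond between exactly the two carbons that need oxygen and makes the C10 configuration of 22 irrelevant.

**C1–C10 and C9–C10 (the carrying disconnection).** Ketone 22 is cut on both sides of C10 into hydrindanone 18 and diazoethane 20 (from nitrosourea 19). The cut is made here because C10 is the only ring carbon that bears a one-carbon branch and has a carbonyl-derived neighbour. The forward reaction has to insert CH(CH3) between C1 and C9, not between C1 and C2.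

**C1–C9 of the six-membered ring.** Ketone 18 comes from β-keto ester 17 by loss of the ester, and 17 from diester 16 by Dieckmann closure. The two ester carbonyls of 16 are seven atoms apart, so either sense of condensation gives a six-membered ring and, after decarboxylation, the same ketone.

**C7–C8 and the C7 carbinol.** Diester 16 is the saturated form of ynoate 15, which is cut at C7–C8 into keto ester 12 and ethyl propiolate 13. A small acetylide adding to the cyclopentanone anti to the neighbouring isopropyl group sets the C7 oxygen cis to isopropyl and to the C3 methyl, and brings in C8, C9 and an ester carbon in the right oxidation state.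

**C3–C2 and the quaternary centre.** Keto ester 12 is the cleavage product of methylidene ester 10, and 10 is the Johnson–Claisen product of allylic alcohol 7 and orthoester 8. The sigmatropic shift puts the acetate arm on the methyl-bearing carbon only, which avoids the regiochemical problem of alkylating a ketone with two tertiary α-carbons.

**Cyclopentane from the chiral pool.** Alcohol 7 comes from enal 6, the aldol condensation product of keto aldehyde 4, which is the cleavage product of menthene 2, made from (S)-limonene 1. The limonene stereocentre becomes C6 and relays its configuration to C3 (step 5) and C7 (step 7).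

## Alternatives that were turned down

**Alternative 1:** The C6–C7 bond is cut. The forward key step is a Lewis-acid-promoted type-one carbonyl-ene reaction of the cycloheptenone A1, in which the C7 ketone takes the trisubstituted alkene of the side chain on C3 and gives the isopropenyl alcohol A2. In its favour: it is convergent, the C1=C10 alkene is in place from the start, and the cyclic transition state puts hydroxyl and isopropenyl cis. Against it: A1 needs an enantioselective all-carbon quaternary centre beside the ketone of a seven-membered ring, ketones are poor enophiles, and the cis ring fusion of a five-membered ring on a flexible seven-membered ring is less secure than on a small ring. It is stronger than the chosen plan in step count and in the fixed alkene position. The chosen plan offers instead a chiral-pool stereocentre that controls C3 and C7 by a sigmatropic and a 1,2-induction relay, and a seven-membered ring that is made late by one insertion.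

**Alternative 2:** The C3–C4 bond is cut, with a temporary C2–C5 bond. The forward key step is the crossed intramolecular photocycloaddition of enone A3 to the bicyclo[2.1.1]hexane A4; reductive cleavage of the C2–C5 bond then gives the ketone A5. In its favour: the quaternary C3 and the cis fusion are forced by the tether in one step. Against it: cycloheptenones isomerise on irradiation to reactive twisted isomers. The cleavage must choose the C2–C5 bond over the C2–C3 bond. A5 still lacks the C10 methyl. The C6/C7 relationship and the absolute configuration must be set in A3 by an acyclic addition with little bias. It is not stronger than the chosen plan on any point that matters here.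

**Alternative 3:** The C2–C3, C6–C7 and C7–O bonds are cut at once. The forward key step is an enzymatic cyclisation of farnesyl diphosphate A6 by a class-one sesquiterpene cyclase to the alcohol A7, which is identical with compound 26. In its favour: one step builds both rings, three stereocentres and the alkene. This is clearly stronger in step economy, because only steps 16 to 18 would remain. Against it: it needs an enzyme whose product has exactly this configuration, a supply of A6 or an engineered host, and tolerance of the product mixtures such cyclases give. The chosen plan offers independence from a particular enzyme, a traceable origin for every stereocentre, and access to analogues by changing 20 or 29.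

Key step: step 12

Remark on the chemistry: the C7 hydroxyl is carried from step 7 to step 15 as its triethylsilyl ether, which is expected to survive alkoxide, hot chloride and amide bases that would strip a trimethylsilyl ether; ketone 22 is carried as the mixture of its two C10 epimers.

## Route

Step 1
Reactants: 1 (S)-(−)-limonene
Product: 2 (4S)-1-methyl-4-(propan-2-yl)cyclohex-1-ene
Conditions: H2 (1 atm), RhCl(PPh3)3 (cat.), benzene, rt
Reagents that add atoms: none
Why: Homogeneous hydrogenation with RhCl(PPh3)3 reduces the 1,1-disubstituted isopropenyl alkene much faster than the trisubstituted ring alkene, which is kept for the cleavage; the stereocentre is untouched.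

Step 2
Reactants: 2 (4S)-1-methyl-4-(propan-2-yl)cyclohex-1-ene
Product: 4 (3S)-6-oxo-3-(propan-2-yl)heptanal, via ozonide 3 (not isolated)
Conditions: O3, CH2Cl2, −78 °C; then Me2S, −78 °C → rt
Reagents that add atoms: ozone, [O-][O+]=O
Why: Ozonolysis with reductive work-up cleaves the only alkene to a methyl ketone and an aldehyde; the stereocentre is β to the aldehyde and cannot enolise.

Step 3
Reactants: 4 (3S)-6-oxo-3-(propan-2-yl)heptanal
Product: 6 (5R)-2-methyl-5-(propan-2-yl)cyclopent-1-ene-1-carbaldehyde, via aldol adduct 5 (not isolated)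
Conditions: piperidine (cat.), AcOH (cat.), benzene, reflux (Dean–Stark)
Reagents that add atoms: none
Why: Enamine-mediated intramolecular aldol condensation: the amine condenses with the aldehyde rather than the ketone, the enamine carbon closes the five-membered ring onto the ketone and water is lost to the conjugated enal. The isomeric acetylcyclopentene is the product of hydroxide conditions, not of amine–acid catalysis.

Step 4
Reactants: 6 (5R)-2-methyl-5-(propan-2-yl)cyclopent-1-ene-1-carbaldehyde
Product: 7 [(5R)-2-methyl-5-(propan-2-yl)cyclopent-1-en-1-yl]methanol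
Conditions: NaBH4, CeCl3·7H2O, MeOH, 0 °C
Reagents that add atoms: none
Why: Luche reduction gives clean 1,2-reduction of the fully substituted enal to the allylic alcohol.

Step 5
Reactants: 7 [(5R)-2-methyl-5-(propan-2-yl)cyclopent-1-en-1-yl]methanol; 8 triethyl orthoacetate
Product: 10 ethyl 2-[(1R,3R)-1-methyl-2-methylidene-3-(propan-2-yl)cyclopentyl]acetate, via ketene acetal 9 (not isolated)
Conditions: EtCO2H (cat.), 140–170 °C, EtOH distilled off
Reagents that add atoms: none
Why: Johnson–Claisen rearrangement: ketene acetal 9 rearranges through a chair [3,3] transition state and delivers the acetate carbon to the methyl-bearing alkene carbon only. The oxygen-bearing arm should pass over the ring face away from the isopropyl group on the neighbouring carbon, so the new quaternary centre has methyl cis and the acetate arm trans to isopropyl.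

Step 6
Reactants: 10 ethyl 2-[(1R,3R)-1-methyl-2-methylidene-3-(propan-2-yl)cyclopentyl]acetate
Product: 12 ethyl 2-[(1R,3R)-1-methyl-2-oxo-3-(propan-2-yl)cyclopentyl]acetate, via ozonide 11 (not isolated)
Conditions: O3, CH2Cl2, −78 °C; then Me2S, −78 °C → rt
Reagents that add atoms: ozone, [O-][O+]=O
Why: Ozonolysis of the 1,1-disubstituted alkene gives the C7 ketone; the neutral reductive work-up should leave the now enolisable isopropyl-bearing centre untouched.

Step 7
Reactants: 12 ethyl 2-[(1R,3R)-1-methyl-2-oxo-3-(propan-2-yl)cyclopentyl]acetate; 13 ethyl propiolate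
Product: 15 ethyl 3-[(1S,2R,5R)-2-(2-ethoxy-2-oxoethyl)-2-methyl-5-(propan-2-yl)-1-(triethylsilyloxy)cyclopentyl]prop-2-ynoate, via lithium alkoxide 14 (not isolated)
Conditions: 13, LiN(SiMe3)2, THF, −78 °C; then 12, −78 °C; then Et3SiOTf, −78 → 0 °C
Reagents that add atoms: triethylsilyl trifluoromethanesulfonate, CC[Si](CC)(CC)OS(=O)(=O)C(F)(F)F
Why: Addition of a lithium acetylide to a ketone; the stabilised acetylide does not attack ester carbonyls at −78 °C. The small linear nucleophile should enter anti to the isopropyl group on the adjacent carbon, so the C7 oxygen ends cis to isopropyl and to the C3 methyl; silylation of alkoxide 14 in the same flask prevents later lactonisation.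

Step 8
Reactants: 15 ethyl 3-[(1S,2R,5R)-2-(2-ethoxy-2-oxoethyl)-2-methyl-5-(propan-2-yl)-1-(triethylsilyloxy)cyclopentyl]prop-2-ynoate
Product: 16 ethyl 3-[(1S,2R,5R)-2-(2-ethoxy-2-oxoethyl)-2-methyl-5-(propan-2-yl)-1-(triethylsilyloxy)cyclopentyl]propanoate
Conditions: H2 (1 atm), Pd/C, EtOAc, rt
Reagents that add atoms: none
Why: Catalytic hydrogenation saturates the alkyne; esters and the silyl ether are inert, and the silyl ether keeps the γ-oxygen from closing a lactone.

Step 9
Reactants: 16 ethyl 3-[(1S,2R,5R)-2-(2-ethoxy-2-oxoethyl)-2-methyl-5-(propan-2-yl)-1-(triethylsilyloxy)cyclopentyl]propanoate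
Product: 17 ethyl (3R,3aS,7aR)-7a-methyl-6-oxo-3-(propan-2-yl)-3a-(triethylsilyloxy)octahydro-1H-indene-5-carboxylate
Conditions: KOtBu, THF, 0 °C → rt
Reagents that add atoms: none
Why: Dieckmann condensation of a 1,7-diester: the less hindered enolate at C9 should attack the acetate carbonyl (C1), and the reverse sense would give the same ketone after step 10. The two arms are cis on the cyclopentane, so the six-membered ring closes cis-fused, and deprotonation of the β-keto ester drives the equilibrium.

Step 10
Reactants: 17 ethyl (3R,3aS,7aR)-7a-methyl-6-oxo-3-(propan-2-yl)-3a-(triethylsilyloxy)octahydro-1H-indene-5-carboxylate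
Product: 18 (1R,3aR,7aS)-3a-methyl-1-(propan-2-yl)-7a-(triethylsilyloxy)octahydro-5H-inden-5-one
Conditions: LiCl, H2O, DMSO, 150 °C
Reagents that add atoms: none
Why: Krapcho dealkoxycarbonylation under near-neutral conditions; the silyloxy group is γ to the ketone, so β-elimination is not possible.

Step 11
Reactants: 19 N-ethyl-N-nitrosourea
Product: 20 diazoethane (dried toluene solution, used at once)
Conditions: KOH (aq.), toluene, 0 °C; organic layer dried over KOH pellets
Reagents that add atoms: none
Why: Base-induced cleavage of an N-alkyl-N-nitrosourea is the standard preparation of a non-stabilised diazoalkane; hydroxide attacks the urea carbonyl and the diazotate loses water.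

Step 12
Reactants: 18 (1R,3aR,7aS)-3a-methyl-1-(propan-2-yl)-7a-(triethylsilyloxy)octahydro-5H-inden-5-one; 20 diazoethane
Product: 22 (1R,3aR,8aS)-3a,6-dimethyl-1-(propan-2-yl)-8a-(triethylsilyloxy)octahydroazulen-5(1H)-one as both C6 epimers, via diazonium betaine 21 (not isolated)
Conditions: Sc(OTf)3 (10 mol %), 20 (about 2 equiv, added slowly), toluene, −78 °C
Reagents that add atoms: none
Why: Sc(OTf)3 binds the C1 carbonyl of 18 and the nucleophilic carbon of 20 adds to it to give betaine 21; the ring bond anti to the departing nitrogen then shifts from C1 to the new carbon as dinitrogen leaves, which forms C9–C10 beside the C1–C10 bond already made and returns the carbonyl. The closest known reaction type is the Lewis-acid-catalysed (scandium triflate or organoaluminium) one-carbon homologation of cycloalkanones with non-stabilised diazoalkanes, a Tiffeneau–Demjanov-type 1,2-shift. The seven-membered ring is not closed by a cyclisation; it arises by ring enlargement, the 1,2-migration of a ring carbon of the six-membered ring onto the inserted carbon. The one new stereocentre, C10 of the atom labels, is not controlled and need not be, because it becomes trigonal in step 13. The selectivity that matters is migration of C9 and not of C2: C2 is a neopentyl methylene held against the quaternary C3, and in the rotamer of 21 that places C2 anti to the leaving group either the methyl or the hydrogen of the new carbon must sit gauche to C2, whereas the rotamer that migrates C9 can turn the methyl toward the oxygen and away from C2. A second insertion should be slow because 22 is an α-branched, more hindered ketone, and the silyl ether is a spectator at this temperature.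

Step 13
Reactants: 22 (1R,3aR,8aS)-3a,6-dimethyl-1-(propan-2-yl)-8a-(triethylsilyloxy)octahydroazulen-5(1H)-one
Product: 24 (1R,3aR,8aS)-3a,6-dimethyl-1-(propan-2-yl)-8a-(triethylsilyloxy)-1,2,3,3a,4,7,8,8a-octahydroazulen-5-yl trifluoromethanesulfonate, via lithium enolate 23 (not isolated)
Conditions: LiN(iPr)2 (0.95 equiv), THF, −78 °C → rt; then PhNTf2, 0 °C → rt
Reagents that add atoms: N-phenylbis(trifluoromethanesulfonimide), O=S(=O)(N(c1ccccc1)S(=O)(=O)C(F)(F)F)C(F)(F)F
Why: With slightly less than one equivalent of base the lithium enolates equilibrate through the remaining ketone toward the more substituted enolate 23 (C1=C10), which the triflimide traps on oxygen; both C10 epimers of 22 converge here.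

Step 14
Reactants: 24 (1R,3aR,8aS)-3a,6-dimethyl-1-(propan-2-yl)-8a-(triethylsilyloxy)-1,2,3,3a,4,7,8,8a-octahydroazulen-5-yl trifluoromethanesulfonate
Product: 25 triethyl{[(3R,3aS,8aR)-6,8a-dimethyl-3-(propan-2-yl)-2,3,4,5,8,8a-hexahydroazulen-3a(1H)-yl]oxy}silane
Conditions: Pd(OAc)2 (cat.), PPh3, Bu3N, HCO2H, DMF, 60 °C
Reagents that add atoms: none
Why: Palladium-catalysed formate reduction of an enol triflate: oxidative addition to zerovalent palladium, exchange for formate, loss of CO2 and reductive elimination replace the triflate by hydrogen without moving the double bond.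

Step 15
Reactants: 25 triethyl{[(3R,3aS,8aR)-6,8a-dimethyl-3-(propan-2-yl)-2,3,4,5,8,8a-hexahydroazulen-3a(1H)-yl]oxy}silane
Product: 26 (3R,3aS,8aR)-6,8a-dimethyl-3-(propan-2-yl)-2,3,4,5,8,8a-hexahydroazulen-3a(1H)-ol
Conditions: Bu4NF, THF, rt → 50 °C
Reagents that add atoms: none
Why: Fluoride cleaves the tertiary silyl ether; the isolated trisubstituted alkene is inert.

Step 16
Reactants: 26 (3R,3aS,8aR)-6,8a-dimethyl-3-(propan-2-yl)-2,3,4,5,8,8a-hexahydroazulen-3a(1H)-ol
Product: 27 (3R,3aS,6S,7R,8aR)-6,7-epoxy-6,8a-dimethyl-3-(propan-2-yl)decahydroazulen-3a-ol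
Conditions: VO(acac)2 (cat.), t-BuOOH, CH2Cl2, 0 °C → rt
Reagents that add atoms: tert-butyl hydroperoxide, CC(C)(C)OO
Why: Hydroxyl-directed epoxidation: the vanadium alkoxide of the C7 hydroxyl carries the peroxide across the seven-membered ring and delivers oxygen to the alkene face on which the hydroxyl sits, giving the epoxide cis to the C7 hydroxyl.

Step 17
Reactants: 27 (3R,3aS,6S,7R,8aR)-6,7-epoxy-6,8a-dimethyl-3-(propan-2-yl)decahydroazulen-3a-ol
Product: 28 (3R,3aS,6R,7R,8aR)-6,8a-dimethyl-3-(propan-2-yl)decahydroazulene-3a,6,7-triol
Conditions: HClO4 (cat.), THF–H2O, 0 °C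
Reagents that add atoms: water, O
Why: Acid-catalysed epoxide hydrolysis: water attacks the tertiary C10 from the face opposite the epoxide oxygen (inversion), while the C1 oxygen keeps its place, which gives the trans-diol. The C7 hydroxyl is on the same face as the epoxide and cannot reach the backside of C10.

Step 18
Reactants: 28 (3R,3aS,6R,7R,8aR)-6,8a-dimethyl-3-(propan-2-yl)decahydroazulene-3a,6,7-triol; 29 4-methoxybenzoyl chloride
Product: 30 (1R,3aR,5R,6R,8aS)-6,8a-dihydroxy-3a,6-dimethyl-1-(propan-2-yl)decahydroazulen-5-yl 4-methoxybenzoate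
Conditions: pyridine, DMAP (cat.), CH2Cl2, 0 °C → rt
Reagents that add atoms: none
Why: DMAP-catalysed acylation; only the secondary C1 hydroxyl should react, the two tertiary hydroxyls being inert under these conditions.

## Compound list

1 | (S)-(−)-limonene, (4S)-1-methyl-4-(prop-1-en-2-yl)cyclohex-1-ene | C=C(C)[C@H]1CCC(C)=CC1 | starting material
2 | (4S)-1-methyl-4-(propan-2-yl)cyclohex-1-ene | CC(C)[C@H]1CCC(C)=CC1 | intermediate
3 | ozonide of 2, (4S)-1-methyl-4-(propan-2-yl)-7,8,9-trioxabicyclo[4.2.1]nonane (epimers at the acetal carbons) | CC(C)[C@H]1CCC2(C)OOC(C1)O2 | intermediate (not isolated)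
4 | (3S)-6-oxo-3-(propan-2-yl)heptanal | CC(C)[C@H](CC=O)CCC(C)=O | intermediate
5 | aldol adduct, (5R)-2-hydroxy-2-methyl-5-(propan-2-yl)cyclopentane-1-carbaldehyde (mixture at C1 and C2) | CC(C)[C@H]1CCC(C)(O)C1C=O | intermediate (not isolated)
6 | (5R)-2-methyl-5-(propan-2-yl)cyclopent-1-ene-1-carbaldehyde | CC(C)[C@H]1CCC(C)=C1C=O | intermediate
7 | [(5R)-2-methyl-5-(propan-2-yl)cyclopent-1-en-1-yl]methanol | CC(C)[C@H]1CCC(C)=C1CO | intermediate
8 | triethyl orthoacetate (1,1,1-triethoxyethane) | CC(OCC)(OCC)OCC | starting material
9 | ketene acetal, 1-ethoxy-1-{[(5R)-2-methyl-5-(propan-2-yl)cyclopent-1-en-1-yl]methoxy}ethene | CC(C)[C@H]1CCC(C)=C1COC(=C)OCC | intermediate (not isolated)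
10 | ethyl 2-[(1R,3R)-1-methyl-2-methylidene-3-(propan-2-yl)cyclopentyl]acetate | CCOC(=O)C[C@@]1(C)CC[C@H](C(C)C)C1=C | intermediate
11 | ozonide of 10 (spiro-1,2,4-trioxolane at the former methylidene-bearing carbon; epimers at the spiro carbon) | CCOC(=O)C[C@@]1(C)CC[C@H](C(C)C)C12OOCO2 | intermediate (not isolated)
12 | ethyl 2-[(1R,3R)-1-methyl-2-oxo-3-(propan-2-yl)cyclopentyl]acetate | CCOC(=O)C[C@@]1(C)CC[C@H](C(C)C)C1=O | intermediate
13 | ethyl propiolate (ethyl prop-2-ynoate) | C#CC(=O)OCC | starting material
14 | lithium alkoxide of the propargylic alcohol (15 with OLi in place of the silyloxy group) | CCOC(=O)C[C@@]1(C)CC[C@H](C(C)C)[C@@]1(O[Li])C#CC(=O)OCC | intermediate (not isolated)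
15 | ethyl 3-[(1S,2R,5R)-2-(2-ethoxy-2-oxoethyl)-2-methyl-5-(propan-2-yl)-1-(triethylsilyloxy)cyclopentyl]prop-2-ynoate | CCOC(=O)C[C@@]1(C)CC[C@H](C(C)C)[C@@]1(O[Si](CC)(CC)CC)C#CC(=O)OCC | intermediate
16 | ethyl 3-[(1S,2R,5R)-2-(2-ethoxy-2-oxoethyl)-2-methyl-5-(propan-2-yl)-1-(triethylsilyloxy)cyclopentyl]propanoate | CCOC(=O)C[C@@]1(C)CC[C@H](C(C)C)[C@@]1(O[Si](CC)(CC)CC)CCC(=O)OCC | intermediate
17 | ethyl (3R,3aS,7aR)-7a-methyl-6-oxo-3-(propan-2-yl)-3a-(triethylsilyloxy)octahydro-1H-indene-5-carboxylate (C5 epimers and enol) | O=C1C[C@@]2(C)CC[C@H](C(C)C)[C@@]2(O[Si](CC)(CC)CC)CC1C(=O)OCC | intermediate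
18 | (1R,3aR,7aS)-3a-methyl-1-(propan-2-yl)-7a-(triethylsilyloxy)octahydro-5H-inden-5-one | O=C1C[C@@]2(C)CC[C@H](C(C)C)[C@@]2(O[Si](CC)(CC)CC)CC1 | intermediate
19 | N-ethyl-N-nitrosourea | CCN(N=O)C(N)=O | starting material
20 | diazoethane | CC=[N+]=[N-] | intermediate
21 | diazonium betaine (C1 alkoxide of 18 bearing a 1-diazonioethyl group on C1) | [O-]C1(C(C)[N+]#N)C[C@@]2(C)CC[C@H](C(C)C)[C@@]2(O[Si](CC)(CC)CC)CC1 | intermediate (not isolated)
22 | (1R,3aR,8aS)-3a,6-dimethyl-1-(propan-2-yl)-8a-(triethylsilyloxy)octahydroazulen-5(1H)-one (both C6 epimers; C6 is C10 of the atom labels) | O=C1C[C@@]2(C)CC[C@H](C(C)C)[C@@]2(O[Si](CC)(CC)CC)CCC1C | intermediate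
23 | lithium enolate of 22 (C1=C10) | CC1=C(O[Li])C[C@@]2(C)CC[C@H](C(C)C)[C@@]2(O[Si](CC)(CC)CC)CC1 | intermediate (not isolated)
24 | (1R,3aR,8aS)-3a,6-dimethyl-1-(propan-2-yl)-8a-(triethylsilyloxy)-1,2,3,3a,4,7,8,8a-octahydroazulen-5-yl trifluoromethanesulfonate | CC1=C(OS(=O)(=O)C(F)(F)F)C[C@@]2(C)CC[C@H](C(C)C)[C@@]2(O[Si](CC)(CC)CC)CC1 | intermediate
25 | triethyl{[(3R,3aS,8aR)-6,8a-dimethyl-3-(propan-2-yl)-2,3,4,5,8,8a-hexahydroazulen-3a(1H)-yl]oxy}silane | CC1=CC[C@@]2(C)CC[C@H](C(C)C)[C@@]2(O[Si](CC)(CC)CC)CC1 | intermediate
26 | (3R,3aS,8aR)-6,8a-dimethyl-3-(propan-2-yl)-2,3,4,5,8,8a-hexahydroazulen-3a(1H)-ol | CC1=CC[C@@]2(C)CC[C@H](C(C)C)[C@@]2(O)CC1 | intermediate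
27 | (3R,3aS,6S,7R,8aR)-6,7-epoxy-6,8a-dimethyl-3-(propan-2-yl)decahydroazulen-3a-ol (epoxide on the face of the C3a hydroxyl) | O1[C@@H]2C[C@@]3(C)CC[C@H](C(C)C)[C@@]3(O)CC[C@]12C | intermediate
28 | (3R,3aS,6R,7R,8aR)-6,8a-dimethyl-3-(propan-2-yl)decahydroazulene-3a,6,7-triol | O[C@@H]1C[C@@]2(C)CC[C@H](C(C)C)[C@@]2(O)CC[C@@]1(C)O | intermediate
29 | 4-methoxybenzoyl chloride | COc1ccc(cc1)C(Cl)=O | starting material
30 | (1R,3aR,5R,6R,8aS)-6,8a-dihydroxy-3a,6-dimethyl-1-(propan-2-yl)decahydroazulen-5-yl 4-methoxybenzoate (CNP0244624.1) | COc1ccc(C(=O)O[C@@H]2C[C@@]3(C)CC[C@H](C(C)C)[C@@]3(O)CC[C@@]2(C)O)cc1 | target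

## Step count and least certain steps

Total step count: 18. Longest linear sequence: 17 steps (steps 1–10 and 12–18); step 11 is a one-step side branch.

**Step 12 (key step).** The most likely failure is competing migration of the neopentyl C2, which would insert the new carbon on the wrong side of the carbonyl. Lesser risks are a second insertion, closure of the betaine on oxygen to an epoxide, and Lewis-acid decomposition of the diazoalkane before it adds. The fallback is a regiospecific enlargement that does not depend on migratory preference, from 18 back to 22. Kinetic deprotonation of 18 (LiN(iPr)2, Me3SiCl, THF, −78 °C) at the unhindered C9 gives the trimethylsilyl enol ether F1. Ethylidene transfer (Et2Zn, CH3CHI2) gives the methyl-substituted silyloxycyclopropane F2. FeCl3 in DMF cleaves the internal C1–C9 bond by β-scission of the oxygen radical and gives the β-chloro ketone F3. NaOAc in methanol eliminates HCl to the enone F4 (C1 ketone, C9=C10, methyl on C10), and hydrogenation (H2, Pd/C) gives 22.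

**Step 13.** Incomplete equilibration would leave enolisation toward C2, and the isomeric triflate would put the alkene in the wrong place. The fallback sets out from 22 and returns at 25. CuBr2 (EtOAc–CHCl3, reflux) brominates through the more substituted, acid-derived enol to the α-bromo ketone F5 (bromine on C10). Li2CO3 and LiBr in hot DMF give the enone F4 described above. 4-Methylbenzenesulfonohydrazide gives the tosylhydrazone F6. Catecholborane followed by NaOAc then adds hydride at C1 and, through the allylic diazene, moves the double bond to C1=C10 with loss of nitrogen, which gives 25 without any enolate regiochemistry.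

**Step 7.** The stabilised acetylide may enolise the hindered ketone, with loss of configuration at C6, or add slowly and with poor facial selectivity. The fallback sets out from 12 and returns at 16. CH2=CHCH2MgBr with CeCl3 (THF, −78 °C), a non-basic reagent that adds to hindered ketones and spares esters, gives the homoallylic alcohol F7. Et3SiOTf with 2,6-lutidine gives the triethylsilyl ether F8. Hydroboration with 9-BBN and oxidation with NaBO3 give the primary alcohol F9. TEMPO with PhI(OAc)2 in aqueous MeCN gives the carboxylic acid F10, and EtI with K2CO3 in DMF gives 16.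

**Step 17.** Ionisation at C10 may outrun attack by water; the cation could then be captured by the C7 hydroxyl as an oxygen bridge, or undergo hydride shift to a ketone or elimination. The fallback makes the C10–O bond by electrophilic oxidation instead, from 22 back to 28. Me3SiCl, NaI and Et3N in MeCN give the thermodynamic trimethylsilyl enol ether F11. Rubottom oxidation (mCPBA, then mild acid) gives the α-hydroxy ketone F12, with the hydroxyl expected on the face opposite the silyloxy group; this facial preference would have to be confirmed. Me4NBH(OAc)3 delivers hydride to C1 from the face of the new hydroxyl and gives the trans-diol F13, and Bu4NF gives 28.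

**Step 5.** The sigmatropic shift may show poor facial selectivity, or be sluggish because a quaternary centre forms from a tetrasubstituted alkene. The fallback makes the same bond by enolate alkylation, from 6 back to 12. Baeyer–Villiger oxidation of the enal (H2O2, SeO2 cat.) gives the enol formate F14. Two equivalents of MeLi release the lithium enolate at the methyl-bearing carbon regiospecifically, and ethyl bromoacetate should again enter anti to the isopropyl group to give 12.

## Further compounds

F1 | step 12 | kinetic trimethylsilyl enol ether of 18 (C1=C9) | C[Si](C)(C)OC1=CC[C@]2(O[Si](CC)(CC)CC)[C@@H](C(C)C)CC[C@]2(C)C1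
F2 | step 12 | silyloxycyclopropane from F1 (ethylidene added across C1=C9; cyclopropane epimers) | C[Si](C)(C)OC12C[C@@]3(C)CC[C@H](C(C)C)[C@@]3(O[Si](CC)(CC)CC)CC1C2C
F3 | step 12 | β-chloro ketone (22 with chlorine on C9) | O=C1C[C@@]2(C)CC[C@H](C(C)C)[C@@]2(O[Si](CC)(CC)CC)CC(Cl)C1C
F4 | step 12 | enone (22 with a C9=C10 double bond) | O=C1C[C@@]2(C)CC[C@H](C(C)C)[C@@]2(O[Si](CC)(CC)CC)CC=C1C
F5 | step 13 | α-bromo ketone (22 with bromine on C10) | O=C1C[C@@]2(C)CC[C@H](C(C)C)[C@@]2(O[Si](CC)(CC)CC)CCC1(C)Br
F6 | step 13 | 4-methylbenzenesulfonylhydrazone of enone F4 | Cc1ccc(cc1)S(=O)(=O)NN=C1C[C@@]2(C)CC[C@H](C(C)C)[C@@]2(O[Si](CC)(CC)CC)CC=C1C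
F7 | step 7 | ethyl 2-[(1R,2S,3R)-2-hydroxy-1-methyl-3-(propan-2-yl)-2-(prop-2-en-1-yl)cyclopentyl]acetate | CCOC(=O)C[C@@]1(C)CC[C@H](C(C)C)[C@@]1(O)CC=C
F8 | step 7 | triethylsilyl ether of F7 | CCOC(=O)C[C@@]1(C)CC[C@H](C(C)C)[C@@]1(O[Si](CC)(CC)CC)CC=C
F9 | step 7 | primary alcohol (3-hydroxypropyl arm on C7) | CCOC(=O)C[C@@]1(C)CC[C@H](C(C)C)[C@@]1(O[Si](CC)(CC)CC)CCCO
F10 | step 7 | carboxylic acid (2-carboxyethyl arm on C7) | CCOC(=O)C[C@@]1(C)CC[C@H](C(C)C)[C@@]1(O[Si](CC)(CC)CC)CCC(=O)O
F11 | step 17 | thermodynamic trimethylsilyl enol ether of 22 (C1=C10) | CC1=C(O[Si](C)(C)C)C[C@@]2(C)CC[C@H](C(C)C)[C@@]2(O[Si](CC)(CC)CC)CC1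
F12 | step 17 | α-hydroxy ketone (22 with hydroxyl on C10, C10 configured as in the target) | O=C1C[C@@]2(C)CC[C@H](C(C)C)[C@@]2(O[Si](CC)(CC)CC)CC[C@@]1(C)O
F13 | step 17 | trans-diol (28 with the C7 oxygen still as triethylsilyl ether) | O[C@@H]1C[C@@]2(C)CC[C@H](C(C)C)[C@@]2(O[Si](CC)(CC)CC)CC[C@@]1(C)O
F14 | step 5 | (5R)-2-methyl-5-(propan-2-yl)cyclopent-1-en-1-yl formate | CC(C)[C@H]1CCC(C)=C1OC=O
A1 | alternative 1 | (2R)-2,5-dimethyl-2-(4-methylpent-3-en-1-yl)cyclohept-4-en-1-one | CC1=CC[C@@](C)(CCC=C(C)C)C(=O)CC1
A2 | alternative 1 | (3R,3aS,8aR)-6,8a-dimethyl-3-(prop-1-en-2-yl)-2,3,4,5,8,8a-hexahydroazulen-3a(1H)-ol | CC1=CC[C@@]2(C)CC[C@H](C(C)=C)[C@@]2(O)CC1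
A3 | alternative 2 | (4S)-4-hydroxy-3-methyl-4-[(3S)-4-methylpent-1-en-3-yl]cyclohept-2-en-1-one | CC1=CC(=O)CCC[C@]1(O)[C@H](C=C)C(C)C
A4 | alternative 2 | tricyclic photoadduct (bicyclo[2.1.1]hexane with C2–C5 and C3–C4 bonds, fused to the cycloheptanone) | O=C1[C@@H]2[C@@]3(C)C[C@@H]2[C@H](C(C)C)[C@@]3(O)CCC1
A5 | alternative 2 | (1R,3aR,8aS)-8a-hydroxy-3a-methyl-1-(propan-2-yl)octahydroazulen-5(1H)-one | O=C1C[C@@]2(C)CC[C@H](C(C)C)[C@@]2(O)CCC1
A6 | alternative 3 | (2E,6E)-farnesyl diphosphate | CC(C)=CCC/C(C)=C/CC/C(C)=C/COP(=O)(O)OP(=O)(O)O
A7 | alternative 3 | (3R,3aS,8aR)-6,8a-dimethyl-3-(propan-2-yl)-2,3,4,5,8,8a-hexahydroazulen-3a(1H)-ol (identical with 26) | CC1=CC[C@@]2(C)CC[C@H](C(C)C)[C@@]2(O)CC1
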